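**Strategy.** The target is cut at the C5–C6 bond of the acetoxy-cyclohexane (ring B; clerodane numbering, given below). The feature exploited is ring A: its carbinol carbon C2 lies para to quaternary C5, with the C3=C4 enoate between them, which is the imprint of a phenol alkylated at its para carbon. The key step is an acid-promoted intramolecular para-alkylation (dearomatization) of a flat phenol ether by a tethered diazomethyl ketone; in one operation it closes ring B, creates C5 and relays the single stereocentre C9 to it. The precursor is a PMB-protected phthalan–phenol fused to the furocycloheptenone ring, its C9 carrying CH(CH3)COCHN2. C10, C1, C8, C7 and C2 then follow by substrate control.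

Key step: step 9

Numbering used throughout: ring A = C1, C2, C3, C4, C5, C10 (hydroxy-cyclohexene); ring B = C5, C6, C7, C8, C9, C10 (acetoxy-cyclohexane); lactone C=O is C18 (on C4), lactone CH2 is C19 (on C5); CH3 on C8 is C17, CH3 on C9 is C20; C11 (CH2) and C12 (ketone) follow C9; furan C13 (on C12), C14, C15, C16 (on C1). Ar = 6-[(4-methoxybenzyl)oxy]-1,3-dihydroisobenzofuran-4-yl; PMB = 4-methoxybenzyl.

Assumption: 1, 5 and 11 are treated as catalogue compounds. The C8 centre is α to a carbonyl in 10 and 13–19, is carried as both epimers and is fixed only in step 10, so it is left undefined in those SMILES.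

**Step 1**
Reactants: 1 4-bromo-1,3-dihydroisobenzofuran
Product: 3 7-bromo-1,3-dihydroisobenzofuran-5-ol, via aryl pinacolboronate 2 (not isolated)
Conditions: [Ir(OMe)(cod)]2 (cat.), dtbpy (cat.), B2pin2, THF, 80 °C; then Oxone, acetone/H2O, rt
Reagents that add atoms: bis(pinacolato)diboron, CC1(C)OB(OC1(C)C)B1OC(C)(C)C(C)(C)O1 (boron of 2); Oxone (potassium peroxymonosulfate), [K+].[O-]S(=O)(=O)OO (phenol oxygen)
Why: Sterically controlled Ir-catalysed arene C–H borylation (Hartwig–Miyaura) should select the only ring C–H flanked by two hydrogens, and the C–B bond is then oxidised in the same pot to the phenol.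

**Step 2**
Reactants: 3 7-bromo-1,3-dihydroisobenzofuran-5-ol
Product: 4 4-bromo-6-[(4-methoxybenzyl)oxy]-1,3-dihydroisobenzofuran
Conditions: PMBCl, K2CO3, DMF, 50 °C
Reagents that add atoms: 4-methoxybenzyl chloride, COc1ccc(CCl)cc1
Why: Williamson etherification of the phenoxide; the PMB ether survives the basic and organometallic steps and is designed to leave as a stabilized cation in the key step.

**Step 3**
Reactants: 4 4-bromo-6-[(4-methoxybenzyl)oxy]-1,3-dihydroisobenzofuran; 5 4,4,5,5-tetramethyl-2-(prop-1-en-2-yl)-1,3,2-dioxaborolane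
Product: 6 6-[(4-methoxybenzyl)oxy]-4-(prop-1-en-2-yl)-1,3-dihydroisobenzofuran
Conditions: Pd(dppf)Cl2 (cat.), K2CO3, dioxane/H2O, 90 °C
Reagents that add atoms: none
Why: Suzuki–Miyaura coupling of a mono-ortho-substituted aryl bromide with an alkenylboronate.

**Step 4**
Reactants: 6 6-[(4-methoxybenzyl)oxy]-4-(prop-1-en-2-yl)-1,3-dihydroisobenzofuran
Product: 8 3-methyl-3-Ar-cyclobutan-1-one, via cyclobutaniminium triflate 7 (not isolated)
Conditions: N,N-dimethylacetamide, Tf2O, 2,4,6-collidine, ClCH2CH2Cl, reflux; then H2O
Reagents that add atoms: N,N-dimethylacetamide, CC(=O)N(C)C (two ring carbons); triflic anhydride, O=S(=O)(OS(=O)(=O)C(F)(F)F)C(F)(F)F (counter-ion of 7); water, O (ketone oxygen)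
Why: Ghosez keteniminium–alkene [2+2] cycloaddition: the CH2 terminus of the electron-rich 1,1-disubstituted styrene attacks the iminium carbon and the benzylic cation closes on the enamine carbon, so hydrolysis should give the 3,3-disubstituted, prochiral cyclobutanone.

**Step 5**
Reactants: 8 3-methyl-3-Ar-cyclobutan-1-one
Product: 10 (3S)-2,3-dimethyl-3-Ar-cyclobutan-1-one (both C2 epimers), via lithium enolate 9 (not isolated)
Conditions: (R,R)-bis(1-phenylethyl)amine, n-BuLi, LiCl, THF, −100 °C; then MeI, DMPU, −78 to −40 °C
Reagents that add atoms: n-butyllithium, [Li]CCCC (lithium of 9); iodomethane, CI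
Why: Enantiotopic-group-selective deprotonation of a prochiral 3,3-disubstituted cyclobutanone by a chiral lithium amide (Simpkins–Koga desymmetrization) and enolate C-methylation; which CH2 is deprotonated fixes the quaternary carbon (future C9), the new CH(CH3) centre (future C8) is immaterial, and the antipodal amine is to be used if the sense of induction proves opposite.

**Step 6**
Reactants: 10 (3S)-2,3-dimethyl-3-Ar-cyclobutan-1-one; 11 2-bromofuran-3-carboxylic acid
Product: 14 (3S)-3-Ar-5-(2-bromofuran-3-yl)-2,3-dimethyl-5-oxopentanoic acid (both C2 epimers), via acid chloride 12 (not isolated), via acylcyclobutanone 13 (not isolated)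
Conditions: 11, (COCl)2, DMF (cat.), CH2Cl2, rt, evaporate; 10, LiHMDS (2.2 equiv), THF, −78 °C, then 12; then LiOH, THF/H2O, 0 °C to rt; H3O+
Reagents that add atoms: oxalyl chloride, ClC(=O)C(Cl)=O (chlorine of 12); lithium hydroxide, [Li+].[OH-] (carboxyl oxygen)
Why: Kinetic enolization at the less substituted α-CH2 and Claisen-type C-acylation give a strained 2-acylcyclobutanone; hydroxide attacks its ring ketone and retro-Claisen cleavage expels the stabilized furyl ketone enolate, which unzips the ring into the C11–C12 keto arm and the C8–C7 acid arm.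

**Step 7**
Reactants: 14 (3S)-3-Ar-5-(2-bromofuran-3-yl)-2,3-dimethyl-5-oxopentanoic acid
Product: 15 (9S)-tetracyclic keto acid (furan C16 bonded to arene C1; C9 bears CH3 and CH(CH3)CO2H)
Conditions: Pd(OAc)2 (cat.), PCy3·HBF4 (cat.), K2CO3, PivOH (cat.), DMA, 120 °C
Reagents that add atoms: none
Why: Intramolecular Pd-catalysed direct arylation (concerted metalation–deprotonation, Fagnou conditions): oxidative addition into the activated 2-bromofuran and palladation of the only arene C–H the tether can reach (ortho to the ether oxygen) close the seven-membered ketone ring.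

**Step 8**
Reactants: 15 (9S)-tetracyclic keto acid
Product: 17 (9S)-tetracyclic diazomethyl ketone (C9 bears CH(CH3)COCHN2), via acid chloride 16 (not isolated)
Conditions: 1-chloro-N,N,2-trimethylprop-1-en-1-amine, CH2Cl2, 0 °C; then CH2N2 (excess), Et2O, 0 °C
Reagents that add atoms: 1-chloro-N,N,2-trimethylprop-1-en-1-amine, CC(C)=C(Cl)N(C)C (chlorine of 16); diazomethane, C=[N+]=[N-]
Why: Ghosez's reagent makes the hindered acid chloride under neutral conditions (PMB ether safe), and the chloride acylates diazomethane (first stage of the Arndt–Eistert sequence), the excess removing HCl as CH3Cl.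

**Step 9**
Reactants: 17 (9S)-tetracyclic diazomethyl ketone
Product: 19 pentacyclic cross-conjugated dienone (C5–C6 bond formed; C2 ketone flanked by C3=C4 and C1=C10; C7 and C12 ketones; C19 and C20 syn), via oxocarbenium ion 18 (not isolated)
Conditions: CF3CO2H, anisole, CH2Cl2, −20 to 0 °C
Reagents that add atoms: none
Why: Protonation of the diazo carbon gives an α-keto alkyldiazonium ion, which is displaced with loss of N2 by aromatic carbon C5 (para to the ether oxygen, Ar2-6 participation) to give oxocarbenium ion 18, and transfer of the PMB cation to anisole releases the dienone. The closest known reaction is the Mander acid-promoted intramolecular para-alkylation of phenols and their ethers by diazomethyl ketones. Ring B closes in the 6-exo-tet mode, the leaving group lying outside the new six-membered ring. The new quaternary stereocentre C5 is controlled by C9: C11 is held near the arene plane by the seven-membered ring, so the C8 tether and the C20 methyl lie on opposite faces and C6 can only bond to the face that leaves C19 and C20 syn, as in the target. The step needs C-alkylation at C5 rather than capture of the diazonium ion by trifluoroacetate, ortho attack or ipso attack; C5 is the only oxygen-activated carbon within reach, the ortho carbon C1 is substituted and tied into the furan-bridged ring, and ipso attack at C10 has no para oxygen to stabilize it.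

**Step 10**
Reactants: 19 pentacyclic cross-conjugated dienone
Product: 20 enone triketone (C1=C10 saturated; H10 trans to C19; H1 trans to H10; C17 equatorial and cis to C20)
Conditions: Mn(dpm)3 (cat.), PhSiH3, i-PrOH, rt, degassed; then K2CO3, MeOH, rt
Reagents that add atoms: none
Why: Metal-hydride hydrogen-atom transfer (Magnus/Shenvi conjugate reduction) should deliver H• to C10, because this forms the tertiary C1 radical stabilized by both the C2 ketone and the acylfuran, and from the face opposite the syn-axial C19 and C20 groups (trans ring fusion); carbonate then equilibrates the epimerizable centres C1 (furan equatorial) and C8 (methyl equatorial).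

**Step 11**
Reactants: 20 enone triketone
Product: 21 C7 axial alcohol (OH cis to C19 and C20)
Conditions: NaBH4 (1 equiv), MeOH/CH2Cl2, −78 °C
Reagents that add atoms: none
Why: Low-temperature borohydride reduction should take the saturated C7 ketone in preference to the enone and the furyl ketone, and the syn-axial C19 and C20 groups block axial attack, so hydride enters equatorially and the alcohol is axial.

**Step 12**
Reactants: 21 C7 axial alcohol
Product: 22 C7 acetate
Conditions: Ac2O, Sc(OTf)3 (cat.), MeCN, −20 to 0 °C
Reagents that add atoms: acetic anhydride, CC(=O)OC(C)=O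
Why: Lewis-acid-catalysed acylation (Yamamoto Sc(OTf)3/Ac2O) is strong enough for the hindered axial alcohol and, being cold and non-basic, should leave the enolizable C1 and C11 positions alone.

**Step 13**
Reactants: 22 C7 acetate
Product: 23 18,19-lactone (C18 carbonyl) with C2 ketone
Conditions: CrO3, 3,5-dimethylpyrazole, CH2Cl2, −20 °C
Reagents that add atoms: chromium trioxide, O=[Cr](=O)=O
Why: Cr(VI) allylic oxidation (Salmond reagent): C18 is the only CH2 that is both allylic and α to the ether oxygen, so the dihydrofuran should be oxidised there to the butenolide while the neopentyl ether CH2 (C19) is not activated.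

**Step 14**
Reactants: 23 18,19-lactone with C2 ketone
Product: 24 CNP0182929.1 (target)
Conditions: NaBH4, CeCl3·7H2O, MeOH, −78 °C
Reagents that add atoms: none
Why: Luche 1,2-reduction of the most electrophilic carbonyl (C2 ketone of the 4-oxo-enoate) should spare the furyl ketone, lactone and acetate, and axial hydride attack anti to the axial C1–H gives the equatorial C2 alcohol, cis to H1 and trans to the furan.

**Compound list**
1 | 4-bromo-1,3-dihydroisobenzofuran | Brc1cccc2c1COC2 | starting material
2 | 2-(7-bromo-1,3-dihydroisobenzofuran-5-yl)-4,4,5,5-tetramethyl-1,3,2-dioxaborolane | CC1(C)OB(OC1(C)C)c1cc2c(c(Br)c1)COC2 | intermediate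
3 | 7-bromo-1,3-dihydroisobenzofuran-5-ol | Oc1cc2c(c(Br)c1)COC2 | intermediate
4 | 4-bromo-6-[(4-methoxybenzyl)oxy]-1,3-dihydroisobenzofuran | COc1ccc(COc2cc3c(c(Br)c2)COC3)cc1 | intermediate
5 | 4,4,5,5-tetramethyl-2-(prop-1-en-2-yl)-1,3,2-dioxaborolane | CC(=C)B1OC(C)(C)C(C)(C)O1 | starting material
6 | 6-[(4-methoxybenzyl)oxy]-4-(prop-1-en-2-yl)-1,3-dihydroisobenzofuran | COc1ccc(COc2cc3c(c(c2)C(C)=C)COC3)cc1 | intermediate
7 | N,N-dimethyl-3-methyl-3-Ar-cyclobutan-1-iminium triflate | COc1ccc(COc2cc3c(c(c2)C2(C)CC(=[N+](C)C)C2)COC3)cc1.[O-]S(=O)(=O)C(F)(F)F | intermediate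
8 | 3-methyl-3-Ar-cyclobutan-1-one (prochiral) | COc1ccc(COc2cc3c(c(c2)C2(C)CC(=O)C2)COC3)cc1 | intermediate
9 | lithium (3S)-3-methyl-3-Ar-cyclobut-1-en-1-olate | COc1ccc(COc2cc3c(c(c2)[C@@]2(C)CC([O-])=C2)COC3)cc1.[Li+] | intermediate
10 | (3S)-2,3-dimethyl-3-Ar-cyclobutan-1-one, C2 epimers | COc1ccc(COc2cc3c(c(c2)[C@@]2(C)CC(=O)C2C)COC3)cc1 | intermediate
11 | 2-bromofuran-3-carboxylic acid | OC(=O)c1ccoc1Br | starting material
12 | 2-bromofuran-3-carbonyl chloride | ClC(=O)c1ccoc1Br | intermediate
13 | 4-(2-bromofuran-3-carbonyl) derivative of 10 (quaternary centre unchanged) | COc1ccc(COc2cc3c(c(c2)[C@@]2(C)C(C(=O)c4ccoc4Br)C(=O)C2C)COC3)cc1 | intermediate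
14 | (3S)-3-Ar-5-(2-bromofuran-3-yl)-2,3-dimethyl-5-oxopentanoic acid, C2 epimers | COc1ccc(COc2cc3c(c(c2)[C@@](C)(CC(=O)c2ccoc2Br)C(C)C(=O)O)COC3)cc1 | intermediate
15 | (9S)-tetracyclic keto acid: PMB-protected phthalan–phenol fused through C1–C16 and C10–C9–C11–C12 to the furan (cyclohepta[b]furan-4-one ring); C9 bears CH3 and CH(CH3)CO2H | COc1ccc(COc2cc3c(c4c2-c2occc2C(=O)C[C@@]4(C)C(C)C(=O)O)COC3)cc1 | intermediate
16 | acid chloride of 15 | COc1ccc(COc2cc3c(c4c2-c2occc2C(=O)C[C@@]4(C)C(C)C(=O)Cl)COC3)cc1 | intermediate
17 | (9S)-diazomethyl ketone of 15 (C9 bears CH(CH3)COCHN2) | COc1ccc(COc2cc3c(c4c2-c2occc2C(=O)C[C@@]4(C)C(C)C(=O)C=[N+]=[N-])COC3)cc1 | intermediate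
18 | O-PMB oxocarbenium ion of dienone 19 (cation) | O=C1C[C@@]23COCC2=CC(=[O+]Cc2ccc(OC)cc2)C(c2occc2C(=O)C[C@@]4(C)C1C)=C34 | intermediate
19 | pentacyclic dienone: 2,7,12-trione, C3=C4 and C1=C10, cyclic ether C18H2–O–C19H2, C19 and C20 syn, (9S), C8 epimers | O=C1C[C@@]23COCC2=CC(=O)C(c2occc2C(=O)C[C@@]4(C)C1C)=C34 | intermediate
20 | enone triketone: 2,7,12-trione, C3=C4, trans ring fusion (H10 anti to C19), H1 anti to H10, C17 cis to C20 | O=C1C[C@@]23COCC2=CC(=O)[C@H]2c4occc4C(=O)C[C@@](C)([C@@H]1C)[C@@H]23 | intermediate
21 | C7 axial alcohol of 20 (OH on the face of C19 and C20) | O[C@@H]1C[C@@]23COCC2=CC(=O)[C@H]2c4occc4C(=O)C[C@@](C)([C@@H]1C)[C@@H]23 | intermediate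
22 | C7 acetate of 21 | CC(=O)O[C@@H]1C[C@@]23COCC2=CC(=O)[C@H]2c4occc4C(=O)C[C@@](C)([C@@H]1C)[C@@H]23 | intermediate
23 | 7-acetoxy-2,12-dioxo-18,19-lactone (C18 carbonyl), C3=C4 | CC(=O)O[C@@H]1C[C@@]23COC(=O)C2=CC(=O)[C@H]2c4occc4C(=O)C[C@@](C)([C@@H]1C)[C@@H]23 | intermediate
24 | CNP0182929.1: 2-OH, 7-OAc, C17, C19 and C20 on one face; H10 and the C1–C16 bond on the other | CC(=O)O[C@@H]1C[C@@]23COC(=O)C2=C[C@H](O)[C@H]2c4occc4C(=O)C[C@@](C)([C@@H]1C)[C@@H]23 | target

**Summary**
Total step count: 14. Longest linear sequence: 14 steps (1 to 24); 5 and 11 enter as bought fragments.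

**Steps most likely to fail**

Step 10. Hydrogen-atom transfer may go to the C3=C4 arm of the dienone as well as to C1=C10, or may stall at the fully substituted C10. The fallback sets out from 19 and returns at 22. Dienone 19 is equilibrated at C8 (K2CO3, MeOH) and its saturated C7 ketone reduced with NaBH4 at −78 °C, where the cross-conjugated dienone should not react, to give the dienone alcohol F1. Acetylation (Ac2O, Sc(OTf)3) gives the dienone acetate F2. With the C7 carbonyl gone, the C5–C6 bond can no longer be lost as an enolate on electron transfer, so a dissolving-electron method becomes safe. SmI2/HMPA/t-BuOH at −78 °C should reduce the arm whose enolate is conjugated with the acylfuran (C1=C10), protonating C10 on the open face, and DBU then sets C1 to give 22.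

Step 9. Capture of the protonated diazoketone by trifluoroacetate (O–H insertion), or premature PMB loss followed by C-benzylation, may outrun aryl participation. The fallback sets out from 17 and returns at 19. HBr in AcOH should turn the diazoketone into the bromomethyl ketone and cleave the PMB ether, giving the phenol bromomethyl ketone F3. KOt-Bu in t-BuOH then forms the phenoxide, which can alkylate only through its para carbon (Winstein–Masamune Ar2-6 alkylation), giving 19.

Step 13. Hydrogen abstraction at the electron-poor allylic position may be slow, so that oxidative damage to the furan or over-oxidation at C19 or C1 competes. The fallback sets out from 22 and returns at 23. Radical bromination at C18 (NBS, AIBN, PhCF3, 80 °C) gives the bromo ether F4, which AgNO3 in aqueous acetone hydrolyses to the lactol F5. TEMPO/PhI(OAc)2 then oxidises the lactol to 23.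

**Further compounds**
F1 | step 10 | dienone alcohol (19 with C8 fixed and C7 reduced to the axial alcohol) | O[C@@H]1C[C@@]23COCC2=CC(=O)C(c2occc2C(=O)C[C@@]4(C)[C@@H]1C)=C34
F2 | step 10 | dienone acetate (C7 acetate of F1) | CC(=O)O[C@@H]1C[C@@]23COCC2=CC(=O)C(c2occc2C(=O)C[C@@]4(C)[C@@H]1C)=C34
F3 | step 9 | phenol bromomethyl ketone (17 with OH in place of OPMB and COCH2Br in place of COCHN2) | Oc1cc2c(c3c1-c1occc1C(=O)C[C@@]3(C)C(C)C(=O)CBr)COC2
F4 | step 13 | C18 bromo ether of 22 | CC(=O)O[C@@H]1C[C@@]23COC(Br)C2=CC(=O)[C@H]2c4occc4C(=O)C[C@@](C)([C@@H]1C)[C@@H]23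
F5 | step 13 | C18 lactol of 22 | CC(=O)O[C@@H]1C[C@@]23COC(O)C2=CC(=O)[C@H]2c4occc4C(=O)C[C@@](C)([C@@H]1C)[C@@H]23
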